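# Proposed synthesis of 5,7-dihydroxy-6,8-dimethyl-2-tricosyl-4H-chromen-4-one (13) by biomimetic Claisen folding of a pyranone-masked pentaketide

## Analysis of the target

The target 13 (C34H56O4) is a benzo-fused 4-pyranone. Ring C (O1, C2, C3, C4, C4a, C8a) carries an unbranched C23 chain on C2. Ring A (C4a, C5, C6, C7, C8, C8a) has no hydrogen: oxygen sits on C5, C7 and C8a, carbon on C4a (the C4 carbonyl), C6 and C8 (methyl groups).

There is no stereocentre and no double-bond geometry, so the problem is one of connectivity and regiochemistry only.

The feature that the strategy is tied to is the unbroken nine-carbon chain C5–C6–C7–C8–C8a–C4a–C4–C3–C2, in which every second carbon (C5, C7, C8a, C4, C2) bears oxygen. Rings A and C are thus the folded form of a poly-β-carbonyl chain with methyl branches on C6 and C8 and the C23 tail on C2.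

Sensitive points are the electron-rich ring A, whose phenolates are oxidised by air in base, the pyranone ring, which strong aqueous base opens, and the waxy chain, which limits solubility at low temperature.

The synthesis is hard because a hexasubstituted benzene offers no free position to direct anything. C-Methylation of a 1,3,5-triphenol competes with O-alkylation and geminal dialkylation, and three phenols compete in any late acylation.

One feature helps: the acylphloroglucinol that precedes ring C has a mirror plane through C4a and C7, so ring C can close on either ortho oxygen with the same result.

## Retrosynthetic reasoning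

**13 to 12 (O1–C2).** The enol ether bond O1–C2 is cut first, which leads to the ortho-hydroxyaryl 1,3-diketone 12. The forward reaction is an acid-induced cyclodehydration. Because the two ortho hydroxyl groups of 12 are equivalent, no selectivity is needed.

**12 to 11 (C4a–C5).** The ring A bond C4a–C5 is cut next, which unfolds the benzene ring into the linear tetraketo ester 11. The cut is placed here because C5 is then at the acid oxidation level (an ester) and C4a is a methylene between two ketones, the natural Claisen pair. The methyl-bearing carbons (future C6 and C8) also block the competing aldol foldings, which would make them quaternary. The gain is that ring A, with all six substituents, is no longer bought or decorated but made from a chain. The forward reaction has to close a six-membered ring by C-acylation and aromatise.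

**11 to 10 (the mask).** The ester carbon, the ketone that becomes C7 and the enol oxygen of the ketone that becomes C8a are tied together as the 4-hydroxy-2-pyranone 10. The mask removes three of the five reactive carbonyl groups, gives crystalline intermediates and lowers the charge of every polyanion on the way. The forward reaction has to open the lactone with alkoxide before the Claisen closure; a magnesium alkoxide should do both.

**10 to 7 and 8 (C2–C3).** The C2–C3 bond is cut, which separates the whole C24 acyl unit as the commercial ester 8 from the small acetonyl pyranone 7. The terminal methyl group of 7 is the only terminal enolisable position, so a polyanion of 7 can be acylated there and nowhere else.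

**7 to 5 and 2 (C4–C4a).** The C4–C4a bond is cut, which leads to the trimethylpyranone 5 and the acetyl donor 2. The 6-methyl group of 5 is the only position vinylogous to the lactone carbonyl, so double deprotonation gives a single lateral carbanion.

**5 to 4 to 1 and 2 (lactone, C8–C8a).** The lactone C–O bond of 5 is opened to the diketo ester 4, and the bond that becomes C8–C8a is cut to the commercial β-keto ester 1 and again 2. Compound 1 already holds C5, C6, C7 and C8 with both methyl groups in the right places, so no C-methylation is ever carried out on an aromatic ring.

## Alternatives that were turned down

Alternative 1: The textbook disconnection cuts O1–C2 and C2–C3 and takes ring A from an aromatic starting material.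
- Forward key step: 2,4-dimethylbenzene-1,3,5-triol A1 is C-acetylated to 1-(2,4,6-trihydroxy-3,5-dimethylphenyl)ethan-1-one A2. The lithium polyanion of A2 is acylated with tetracosanoyl chloride A3 in the Baker–Venkataraman manner to give 12, and acid closes 13.
- Why turned down: A1 itself needs two steps from the parent triphenol (twofold formylation and reduction) through air-sensitive intermediates. The three free hydroxyl groups of A2 compete with the enolate for A3, so either protection and deprotection or a sacrificial excess of the C24 unit is needed. The count of about five steps is no lower than that of the chosen route, and no ring is built. This is the route most chemists would draw first.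

Alternative 2: A Diels–Alder and aromatisation construction of ring A cuts C4a–C5 and C8–C8a.
- Forward key step: 1-methoxy-2-methyl-1,3-bis(trimethylsilyloxy)penta-1,3-diene A4, made from 1, adds to ethyl 3-ethoxyprop-2-ynoate A5. Loss of the methoxy group as the alcohol and desilylation give ethyl 2-ethoxy-4,6-dihydroxy-3,5-dimethylbenzoate A6.
- Why turned down: A5 is a push–pull alkyne whose acceptor carbon is deactivated by the ethoxy donor, and A4 is a tetrasubstituted diene that reaches the s-cis form with difficulty, so the cycloaddition is doubtful. After A6 the pyranone still has to be made by Claisen condensation at a doubly ortho-substituted, electron-rich benzoate, and an ethyl ether has to be cleaved. The ring construction wins ring A but costs more steps than it saves.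

Alternative 3: A (5+1) double Claisen condensation cuts both C4a–C5 and C4a–C8a.
- Forward key step: the terminal carbanion of the dianion of heptacosane-2,4-dione A7 attacks one ester of dimethyl 2,4-dimethyl-3-oxopentanedioate A8 to give 11 in the flask. This folds to 12, and acid gives 13, three steps in all.
- Why turned down: A8 has two C–H acids, each flanked by a ketone and an ester, and the terminal carbanion of the A7 dianion is a far stronger base than the enolate of A8. Proton transfer should therefore outrun acylation, and the enolate of A8 so formed is a deactivated acyl acceptor. The chosen route delivers the same five carbons from 1, where the acidic positions are used as the nucleophile and not exposed to one.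

Key step: step 5

## Route

Remark on the chemistry: all β-polycarbonyl compounds are named and drawn as keto forms although they exist as enols or metal chelates. Compounds 4 and 11 are diastereomer mixtures of no consequence, because both centres end as aromatic carbons. Polyanions are drawn as one resonance form.

Step 1
Reactants: 1 methyl 2-methyl-3-oxopentanoate; 2 N-methoxy-N-methylacetamide
Product: 4 methyl 2,4-dimethyl-3,5-dioxohexanoate, via dilithium dienolate 3 (not isolated)
Conditions: LiN(i-Pr)2 (2.1 equiv), THF, −78 to 0 °C; then 2, −78 to 0 °C; aq HCl
Reagents that add atoms: none
Why: Double deprotonation of the β-keto ester gives the 2,4-dianion 3, whose γ-carbon (C4) is the more basic and more nucleophilic site, so the N-methoxy-N-methylamide acylates there only (γ-acylation of a β-keto ester dianion, a Claisen-type condensation); the chelated tetrahedral adduct survives until the quench, which prevents double addition, and the two stereocentres of 4 form without control and are erased later.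

Step 2
Reactants: 4 methyl 2,4-dimethyl-3,5-dioxohexanoate
Product: 5 4-hydroxy-3,5,6-trimethyl-2H-pyran-2-one
Conditions: DBU (1.5 equiv), toluene, reflux; aq HCl
Reagents that add atoms: none
Why: The enol oxygen at C5 attacks the ester carbonyl in a 6-exo-trig lactonisation with loss of methanol, and the acidic 4-hydroxy-2-pyranone is held as its DBU salt, which drives the closure (base-mediated cyclisation of a 3,5-diketo ester, the standard entry to 3,5-dimethyl-4-hydroxy-2-pyranones).

Step 3
Reactants: 5 4-hydroxy-3,5,6-trimethyl-2H-pyran-2-one; 2 N-methoxy-N-methylacetamide
Product: 7 4-hydroxy-3,5-dimethyl-6-(2-oxopropyl)-2H-pyran-2-one, via dilithium dianion 6 (not isolated)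
Conditions: LiN(i-Pr)2 (2.2 equiv), THF–DMPU, −78 °C; then 2, −78 to 0 °C; aq HCl
Reagents that add atoms: none
Why: The first equivalent of base gives the pyronate and the second removes a proton from the 6-methyl group, the only position vinylogous to the lactone carbonyl; this lateral carbanion of 6 is acylated by 2 to a stable chelate that gives the methyl ketone on quench (lateral acylation of a 4-hydroxy-6-methyl-2-pyranone dianion), and the pyronate charge protects the lactone from attack.

Step 4
Reactants: 7 4-hydroxy-3,5-dimethyl-6-(2-oxopropyl)-2H-pyran-2-one; 8 methyl tetracosanoate
Product: 10 4-hydroxy-3,5-dimethyl-6-(2,4-dioxoheptacosyl)-2H-pyran-2-one, via trilithium trianion 9 (not isolated)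
Conditions: 7 (2 equiv), LiN(i-Pr)2 (6.1 equiv), THF, −78 to 0 °C; then 8 in warm THF, 0 °C to rt; aq HCl
Reagents that add atoms: none
Why: Three equivalents of base remove the enol proton, one proton of the doubly activated CH2 and finally one of the terminal methyl group, and the last-formed, least stabilised terminal carbanion of 9 is the one that attacks the ester (terminal Claisen acylation of a 1,3-dicarbonyl polyanion); 9 is used twofold because the new β-diketone is deprotonated by a second equivalent, which returns 7 on work-up; the step forms the C2–C3 bond of the target and brings in the whole chain.

Step 5
Reactants: 10 4-hydroxy-3,5-dimethyl-6-(2,4-dioxoheptacosyl)-2H-pyran-2-one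
Product: 13 5,7-dihydroxy-6,8-dimethyl-2-tricosyl-4H-chromen-4-one, via open-chain tetraketo ester 11 (not isolated), via acylphloroglucinol diketone 12 (not isolated)
Conditions: Mg(OMe)2 (8 equiv), MeOH–THF, reflux, Ar; then conc. HCl to pH 1, 60 °C
Reagents that add atoms: none
Why: Mg(OMe)2 turns 10 into magnesium chelates and opens the lactone by methanolysis at the carbonyl that becomes C5, which frees the enolised ketone that becomes C8a and gives the magnesium complex of the linear ester 11. In 11 the methylene between two ketones (future C4a) attacks the methyl ester in a 6-exo-trig Claisen (Dieckmann-type) closure, and loss of methoxide and enolisation give the aromatic acylphloroglucinol 12, which makes the sequence irreversible. The closest known reaction type is the magnesium-alkoxide-induced conversion of 6-(2-oxoalkyl)-4-hydroxy-2-pyranones and of 3,5,7-triketo esters into acylphloroglucinols, the laboratory counterpart of the Claisen mode of polyketide folding. The selectivity needed is Claisen over aldol closure, and the substrate secures it: the methyl groups on the carbons that become C6 and C8 turn the two aldol closures that dominate in unbranched chains into dead ends, because each would create a quaternary ring carbon that cannot aromatise, and the one remaining aldol acceptor (future C7) is a ketone flanked by two branched carbons and held as a chelated enolate. The ester end is the least acidic β-dicarbonyl unit of 11, so it stays un-enolised and electrophilic while the more acidic diketone methylenes supply the nucleophile. Acidification then lets an ortho hydroxyl group of 12 add to the distal ketone (6-exo-trig), and the hemiketal loses water to give the 4-pyranone ring (cyclodehydration of an ortho-hydroxyaryl 1,3-diketone, the closing step of the Baker–Venkataraman chromone synthesis). Because 12 has a mirror plane through C4a and C7, both hydroxyl groups lead to the same chromone, and no stereocentre is formed. The operation thus makes the C4a–C5 and O1–C2 bonds, consumes the pyranone mask and delivers both rings of 13 with all six ring A substituents in place.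

## Compound list

1 | methyl 2-methyl-3-oxopentanoate (racemic) | CCC(=O)C(C)C(=O)OC | starting material
2 | N-methoxy-N-methylacetamide | CC(=O)N(C)OC | starting material
3 | dilithium 1-methoxy-2-methylpenta-1,3-diene-1,3-diolate (2,4-dianion of 1) | [Li+].[Li+].CC=C([O-])C(C)=C([O-])OC | intermediate
4 | methyl 2,4-dimethyl-3,5-dioxohexanoate (mixture of diastereomers and enol forms) | CC(=O)C(C)C(=O)C(C)C(=O)OC | intermediate
5 | 4-hydroxy-3,5,6-trimethyl-2H-pyran-2-one | CC1=C(C)C(O)=C(C)C(=O)O1 | intermediate
6 | dilithium salt of 5, deprotonated at the 4-hydroxyl and at the 6-methyl group | [Li+].[Li+].[CH2-]C1=C(C)C([O-])=C(C)C(=O)O1 | intermediate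
7 | 4-hydroxy-3,5-dimethyl-6-(2-oxopropyl)-2H-pyran-2-one | CC(=O)CC1=C(C)C(O)=C(C)C(=O)O1 | intermediate
8 | methyl tetracosanoate | CCCCCCCCCCCCCCCCCCCCCCCC(=O)OC | starting material
9 | trilithium salt of 7, deprotonated at the 4-hydroxyl, the ring-bound CH2 and the terminal CH3 | [Li+].[Li+].[Li+].[CH2-]C(=O)[CH-]C1=C(C)C([O-])=C(C)C(=O)O1 | intermediate
10 | 4-hydroxy-3,5-dimethyl-6-(2,4-dioxoheptacosyl)-2H-pyran-2-one | CCCCCCCCCCCCCCCCCCCCCCCC(=O)CC(=O)CC1=C(C)C(O)=C(C)C(=O)O1 | intermediate
11 | methyl 2,4-dimethyl-3,5,7,9-tetraoxodotriacontanoate (mixture of diastereomers and enol forms, present as magnesium chelate) | CCCCCCCCCCCCCCCCCCCCCCCC(=O)CC(=O)CC(=O)C(C)C(=O)C(C)C(=O)OC | intermediate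
12 | 1-(2,4,6-trihydroxy-3,5-dimethylphenyl)hexacosane-1,3-dione | CCCCCCCCCCCCCCCCCCCCCCCC(=O)CC(=O)c1c(O)c(C)c(O)c(C)c1O | intermediate
13 | 5,7-dihydroxy-6,8-dimethyl-2-tricosyl-4H-chromen-4-one | CCCCCCCCCCCCCCCCCCCCCCCc1cc(=O)c2c(O)c(C)c(O)c(C)c2o1 | target

## Step count and risk

Total step count: 5. Longest linear sequence: 5 steps (1 to 4 to 5 to 7 to 10 to 13). No protecting group is used.

**Step 5 (key step).**
- What may go wrong: the substrate is present as a pyronate, a vinylogous carboxylate, so methanolysis of the lactone may be slow. Methoxide-induced retro-Claisen cleavage of the side-chain diketone (loss of the C24 acyl group) can then compete. A second risk is aldol closure of the opened chain from the methylene that becomes C3 onto the ketone that becomes C7. Incomplete cyclodehydration is the least serious problem and is answered by longer acid treatment.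
- Fallback: it sets out from 4 and avoids the lactone altogether. Triple deprotonation of 4 with LiN(i-Pr)2 and acylation of the terminal methyl carbanion with 2 should give methyl 2,4-dimethyl-3,5,7-trioxooctanoate F1, worked up cold and with weak acid to keep it from lactonising. Fourfold deprotonation of F1 and terminal acylation with 8 should give the open-chain ester 11 as an isolated enol mixture. This is then folded with Mg(OMe)2 and closed with acid as in step 5. The route is rejoined at 11, and the Claisen closure no longer depends on ring opening.

**Step 4.**
- What may go wrong: proton transfer from the α-CH2 of the enolisable ester 8 to the strongly basic trianion 9, followed by self-condensation of 8. The low solubility of 8 below 0 °C slows the acylation further, so 7 may be recovered.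
- Fallback: it sets out from 7 and replaces the ester acylation by an alkylation. Trianion 9 is acylated with the small amide 2 (as in step 3) to give 4-hydroxy-3,5-dimethyl-6-(2,4-dioxopentyl)-2H-pyran-2-one F2. Fourfold deprotonation of F2 with LiN(i-Pr)2 and SN2 alkylation of the terminal carbanion with 1-bromodocosane should give 10, where the route is rejoined. An alkylation is irreversible and its product does not quench unreacted polyanion.

**Step 3.**
- What may go wrong: aggregation and low solubility of the dilithium salt 6 can leave the lateral metalation incomplete, and proton exchange between the carbanion and the acetyl group of 2 returns 5.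
- Fallback: it sets out from 5 and uses the fastest reaction of such dianions, aldol addition. Dianion 6 is treated with acetaldehyde at −78 °C to give racemic 4-hydroxy-6-(2-hydroxypropyl)-3,5-dimethyl-2H-pyran-2-one F3. Oxidation of the secondary alcohol with Dess–Martin periodinane in CH2Cl2 should give 7, where the route is rejoined.

## Further compounds

F1 | step 5 | methyl 2,4-dimethyl-3,5,7-trioxooctanoate (mixture of diastereomers and enol forms) | CC(=O)CC(=O)C(C)C(=O)C(C)C(=O)OC
F2 | step 4 | 4-hydroxy-3,5-dimethyl-6-(2,4-dioxopentyl)-2H-pyran-2-one | CC(=O)CC(=O)CC1=C(C)C(O)=C(C)C(=O)O1
F3 | step 3 | 4-hydroxy-6-(2-hydroxypropyl)-3,5-dimethyl-2H-pyran-2-one (racemic) | CC(O)CC1=C(C)C(O)=C(C)C(=O)O1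
A1 | alternative 1 | 2,4-dimethylbenzene-1,3,5-triol | Oc1cc(O)c(C)c(O)c1C
A2 | alternative 1 | 1-(2,4,6-trihydroxy-3,5-dimethylphenyl)ethan-1-one | CC(=O)c1c(O)c(C)c(O)c(C)c1O
A3 | alternative 1 | tetracosanoyl chloride | CCCCCCCCCCCCCCCCCCCCCCCC(=O)Cl
A4 | alternative 2 | 1-methoxy-2-methyl-1,3-bis(trimethylsilyloxy)penta-1,3-diene | COC(O[Si](C)(C)C)=C(C)C(O[Si](C)(C)C)=CC
A5 | alternative 2 | ethyl 3-ethoxyprop-2-ynoate | CCOC#CC(=O)OCC
A6 | alternative 2 | ethyl 2-ethoxy-4,6-dihydroxy-3,5-dimethylbenzoate | CCOC(=O)c1c(OCC)c(C)c(O)c(C)c1O
A7 | alternative 3 | heptacosane-2,4-dione | CCCCCCCCCCCCCCCCCCCCCCCC(=O)CC(C)=O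
A8 | alternative 3 | dimethyl 2,4-dimethyl-3-oxopentanedioate | COC(=O)C(C)C(=O)C(C)C(=O)OC
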